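## The problem

Compound 24 is a cyclopentane in which two neighbouring ring carbons, C1 and C2, are both quaternary stereocentres, while C3 to C5 are methylenes. C1 carries a methyl group and the 4-methylpent-3-enoyl group (acyl carbon C6). C2 carries a methyl group and the arm C1'H2–C2'(=O)–CH2–C(CH3)=CH–CH2, which ends in a 2-methyl-1,4-benzoquinone ring; the two methyl groups are cis and both centres are R. No ring fusion has to be built, but the two centres are contiguous, fully substituted and cannot be epimerised. Neither can be corrected later and no third stereocentre exists to control them, so they must be set as a pair, with the absolute configuration taken from the chiral pool or from a catalyst. The chain is assembled from the ring, a prenyl unit and an (E)-2-methylbut-2-enyl unit bearing the arene. Both joints lie α to a ketone whose alkene is β,γ, so each allyl unit must be attached through its unsubstituted terminus and the E geometry must be carried through. The quinone will not survive nucleophiles, bases or reductants, and the two β,γ-unsaturated ketones slip into conjugation with acid or base through their doubly activated methylenes, so all three groups have to appear at the very end. The feature that opens the route is that C1 (methyl, carbonyl) and C2 (two one-carbon substituents) are C1 and the gem-dimethyl carbon C2 of (+)-camphoric acid (1). Its C3 carboxyl is cis to the C1 carboxyl and stands γ to the C2 methyl on its own face, so it can deliver palladium to that methyl through a six-membered palladacycle and then be removed to leave the C3 methylene.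

## Retrosynthesis

No carbon–carbon bond is cut first: the quinone of 24 is traced to the 2,5-dimethoxy-3-methylphenyl ring of diketone 23. Methyl ethers survive every organometallic and hydride step and are removed oxidatively in one operation at 0 °C, whereas acetal or silyl protection of a hydroquinone would need a separate oxidation afterwards. The forward step must oxidise the arene faster than it touches the alkenes and must not isomerise the enones.

Both ketones of 23 are traced to the carbinols of diol 22. A β,γ-unsaturated ketone has an acidic methylene that would not tolerate the basic allyl metal needed to build the other side chain, so both carbonyls stay as alcohols until one neutral double oxidation. The precursor has no sensitive group, and its two carbinol centres need no control.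

In 22 the bond between the carbinol carbon on C1 (the future C6) and the prenyl CH2 is cut, giving lactol 19, a latent hydroxy aldehyde, and prenylbarium chloride 21 made from prenyl chloride 20. Allyl derivatives of magnesium, zinc, indium or chromium would add through the substituted γ-terminus and give the 1,1-dimethylallyl isomer. The barium reagent is chosen because it reacts at the α-carbon. The forward step must open the lactol at low temperature and hold the α-selectivity.

Lactol 19 comes from lactone 18 by partial reduction, and 18 is cut at the C2'–C3' bond into aldehyde 7 and the allylbarium chloride 16 derived from chloride 15, by way of hydroxy ester 17. Letting the new carbinol oxygen close onto the C1 ester differentiates the two carbonyl carbons without a protecting group and turns a hindered tertiary ester into a lactone that is reduced cleanly to the aldehyde level. The opposite order is not available, because the C1 ester cannot be reduced before the more reactive arm carbonyl, and a dialdehyde would require discrimination between two aldehydes. The forward step must give α-attack with retention of the E alkene.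

Chloride 15 is traced through allylic alcohol 14 to prenyl arene 13, and 13 is cut at the aryl–CH2 bond into bromide 10 (through aryllithium 12) and prenyl bromide 11. Bromide 10 comes from 4-methoxy-2-methylphenol 8 by ortho bromination (9) and O-methylation. Starting from the phenol fixes the substitution pattern of the future quinone without a regiochemical question, and allylic oxidation of the prenyl group sets the E alkene.

Aldehyde 7 is traced to Weinreb amide 6, 6 to acid 5 by cutting the C3–CO2H bond, and 5 to anhydride 4 by opening at the arm carbonyl. The aminolysis marks the carbonyl that is kept and at the same time frees the directing carboxyl for removal, so each operation serves two purposes.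

In anhydride 4 the C1'–C2' bond and the anhydride C–O bond are cut together, which gives half ester 3. The neighbouring cuts, C2–C1' or C1–C2, would require making a quaternary centre next to another one with stereocontrol. This cut instead forms the bond at a primary carbon away from the congestion: C1 is already in place, and C2 becomes a stereocentre simply by the choice between two methyl groups. The precursor contains only the carbons of camphoric acid.

Half ester 3 comes from diester 2 by saponification of the unhindered ester, and 2 from (+)-camphoric acid 1. The C1 carboxyl has to be an ester in the key step, since as a free acid it would direct palladium to its own β-methyl group.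

## Roads not taken

Alternative 1: The cut removes both methyl carbons at once. They would be introduced as the CH2–S–CH2 unit of a thiocarbonyl ylide, released by CsF from chloromethyl (trimethylsilyl)methyl sulfide A2, which adds across the tetrasubstituted alkene of cyclopent-1-ene-1,2-dicarboxylic anhydride A1 to give the thia-propellane A3. Desulfurisation over Ni (Raney type) would then leave the cis-dimethyl anhydride A4.
- Merits: both quaternary centres are formed in one suprafacial step, so the cis relationship is guaranteed, and the materials are cheap.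
- Weak points: A3 and A4 are meso, so the absolute configuration would rest on an enantioselective alcoholysis of a doubly neopentyl anhydride. The carbonyl on C2 must also be lengthened by one carbon (Arndt–Eistert at a quaternary centre) to become C1'–C2'. The dipolarophile is fully substituted.
- Comparison: its key step belongs to a known reaction class and is safer than the C–H carbonylation chosen here. Against that, the chosen plan is enantiopure from the first step and delivers the arm at the right length and oxidation level; its one surplus atom, the directing carboxyl, leaves in a single step.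

Alternative 2: The cut goes through C1–C6 and C2–C1'. Irradiation of the enantiopure dioxinone A5 (whichever enantiomer leads to (1R,2R)-A8) with the symmetrical alkene 1,2-dimethylcyclopentene A6 would give the cis-anti-cis cyclobutane A7. Acetal hydrolysis and retro-aldol opening (de Mayo fragmentation) would then give keto acid A8, with an acetyl group on C1 and the CH2CO2H arm on C2.
- Merits: the alkene is symmetrical, so there is no regiochemical issue; both quaternary centres and the full 1,5-dicarbonyl pattern arrive in two or three operations; the photochemistry is of a well-known type.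
- Weak points: facial selectivity depends only on the remote acetal centre and is often modest in intermolecular cases, although the isomers are diastereomers and separable. The alkene is volatile. The acetyl group would have to be extended to the 4-methylpent-3-enoyl group by attaching a 2-methylprop-1-enyl unit to its methyl carbon without conjugation, which is harder than adding an allyl metal to an aldehyde.
- Comparison: this road is shorter to a ring that carries both carbonyl handles (about three steps against six to aldehyde 7), and its key step is precedented. The chosen plan sets against this an absolute configuration that needs no auxiliary and no separation, and an endgame in which both ketones are made by the same kind of addition.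

Alternative 3: Four bonds are cut (C1–C5, C2–C3, C1–C6, C2–C1'). Butane-2,3-dione A9 condenses with two molecules of dimethyl 3-oxopentanedioate A10 (Weiss–Cook reaction), and decarboxylation in the same pot gives cis-1,5-dimethylbicyclo[3.3.0]octane-3,7-dione A11.
- Merits: it is the cheapest and most scalable entry, and the cis-dimethyl ring fusion is fixed by the bicycle.
- Weak points: A11 has two mirror planes. One ketone must be removed (to monoketone A12). The other ring must then be opened between C6 and its carbonyl carbon with differentiation of enantiotopic methylenes, for example by chiral lithium amide enolisation and ozonolysis or by an enantioselective Baeyer–Villiger oxidation. The enantiomeric purity would then depend on a reagent, and several steps would be spent on a ketone that is not in the target.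
- Comparison: the key step is robust and better proven than the one chosen. The chosen plan has no desymmetrisation, fewer redox corrections and a configuration fixed by the starting material.

Key step: step 3

Remark on the chemistry: the carbinol centres formed in steps 12 and 14 (and the lactol centre of step 13) are not controlled and need not be, since step 15 removes them; compounds 17, 18, 19 and 22 are carried as mixtures of epimers.

## Route

Step 1
Reactants: 1 (1R,3S)-(+)-camphoric acid
Product: 2 dimethyl (1R,3S)-1,2,2-trimethylcyclopentane-1,3-dicarboxylate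
Conditions: MeI, K2CO3, DMF, 25 °C
Reagents that add atoms: iodomethane, CI
Why: Carboxylate O-alkylation (SN2) esterifies both acids, including the tertiary one that resists Fischer esterification; no stereocentre is touched.

Step 2
Reactants: 2 dimethyl (1R,3S)-1,2,2-trimethylcyclopentane-1,3-dicarboxylate
Product: 3 (1S,3R)-3-(methoxycarbonyl)-2,2,3-trimethylcyclopentane-1-carboxylic acid
Conditions: KOH (1.1 equiv), MeOH/H2O, 40 °C; then aq. HCl
Reagents that add atoms: potassium hydroxide, [K+].[OH-]
Why: Saponification is much faster at the secondary ester than at the tertiary, neopentyl-type ester, the classical way to the hindered half ester of camphoric acid; one equivalent of base at moderate temperature should leave the α-carbon of the cis acid unepimerised.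

Step 3
Reactants: 3 (1S,3R)-3-(methoxycarbonyl)-2,2,3-trimethylcyclopentane-1-carboxylic acid
Product: 4 methyl (4aS,5R,7aS)-4a,5-dimethyl-1,3-dioxooctahydrocyclopenta[c]pyran-5-carboxylate (cis-fused glutaric anhydride; ester, anhydride CH2 and anhydride C=O on one ring face, both methyls on the other)
Conditions: Pd(OAc)2 (10 mol %), N-[2-(phenylsulfanyl)ethyl]acetamide (12 mol %), Mo(CO)6 (1.0 equiv), Ag2CO3 (2.0 equiv), (CF3)2CHOH, 80 °C
Reagents that add atoms: molybdenum hexacarbonyl, [Mo].[C-]#[O+].[C-]#[O+].[C-]#[O+].[C-]#[O+].[C-]#[O+].[C-]#[O+]
Why: Proposed new method: the carboxylate of 3 should hold divalent palladium over the C2 methyl on its own ring face, and concerted metalation–deprotonation of that primary C–H bond gives a six-membered palladacycle; CO released from Mo(CO)6 inserts into the Pd–C bond, C–O reductive elimination from the acyl palladium carboxylate forms the anhydride, and Ag2CO3 returns zerovalent palladium to the divalent state. The closest known reaction type is the ligand-enabled, carboxylate-directed γ-methyl C–H functionalisation (arylation, lactonisation, carbonylation to glutaric anhydrides) of open-chain free acids with a β-quaternary gem-dimethyl carbon; a ring-bound secondary acid with a competing ring methylene has not been shown. The one ring formed is the six-membered anhydride, closed by acyl C–O bond formation at palladium and cis-fused to the cyclopentane. The one new stereocentre, the former gem-dimethyl carbon, arises from the choice between two diastereotopic methyl groups and is controlled by the configuration of the carboxyl-bearing carbon, since only the syn methyl can reach palladium in a cis-fused palladacycle. The step needs selectivity for this methyl over the anti methyl, over the ring methylenes β and γ to the acid and over the methyl on the ester-bearing carbon; the preference of carboxylate-assisted palladation for primary C–H bonds, the Thorpe–Ingold effect of the quaternary carbon and the inability of the ester to direct should secure it.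

Step 4
Reactants: 4 methyl (4aS,5R,7aS)-4a,5-dimethyl-1,3-dioxooctahydrocyclopenta[c]pyran-5-carboxylate
Product: 5 (1S,2S,3R)-2-{2-[methoxy(methyl)amino]-2-oxoethyl}-3-(methoxycarbonyl)-2,3-dimethylcyclopentane-1-carboxylic acid
Conditions: MeNH(OMe)·HCl, Et3N, CH2Cl2, 0 → 25 °C; then dilute aq. HCl
Reagents that add atoms: N,O-dimethylhydroxylamine hydrochloride, CNOC.Cl
Why: Aminolysis of a cyclic anhydride; the amine should attack the carbonyl flanked by the CH2 group, because the other one is α-branched and pressed against the ring, giving the Weinreb amide and freeing the ring carboxyl.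

Step 5
Reactants: 5 (1S,2S,3R)-2-{2-[methoxy(methyl)amino]-2-oxoethyl}-3-(methoxycarbonyl)-2,3-dimethylcyclopentane-1-carboxylic acid
Product: 6 methyl (1R,2R)-2-{2-[methoxy(methyl)amino]-2-oxoethyl}-1,2-dimethylcyclopentane-1-carboxylate
Conditions: 9-mesityl-10-phenylacridinium tetrafluoroborate (5 mol %), (PhS)2 (10 mol %), i-Pr2NEt (20 mol %), CF3CH2OH, 450 nm LEDs, 25 °C
Reagents that add atoms: none
Why: Acridinium photoredox hydrodecarboxylation: the carboxylate is oxidised by the excited acridinium, CO2 is lost and the secondary ring radical takes a hydrogen atom from PhSH formed from the disulfide; the carbon becomes a CH2 group, so no stereochemical question arises, and ester and amide are inert.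

Step 6
Reactants: 6 methyl (1R,2R)-2-{2-[methoxy(methyl)amino]-2-oxoethyl}-1,2-dimethylcyclopentane-1-carboxylate
Product: 7 methyl (1R,2R)-1,2-dimethyl-2-(2-oxoethyl)cyclopentane-1-carboxylate
Conditions: i-Bu2AlH (1.2 equiv), THF, −78 °C; aq. KNaC4H4O6 (tartrate)
Reagents that add atoms: none
Why: Weinreb amide reduction stops at the aldehyde because the aluminium-chelated tetrahedral adduct survives until work-up; the tertiary methyl ester reacts much more slowly at −78 °C.

Step 7
Reactants: 8 4-methoxy-2-methylphenol
Product: 9 2-bromo-4-methoxy-6-methylphenol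
Conditions: NBS, CH2Cl2, 0 °C
Reagents that add atoms: N-bromosuccinimide, O=C1CCC(=O)N1Br
Why: Electrophilic aromatic bromination; the hydroxyl group is the strongest director, its para position is blocked and its only free ortho position is brominated.

Step 8
Reactants: 9 2-bromo-4-methoxy-6-methylphenol
Product: 10 1-bromo-2,5-dimethoxy-3-methylbenzene
Conditions: MeI, K2CO3, acetone, 56 °C
Reagents that add atoms: iodomethane, CI
Why: Williamson O-methylation of the phenoxide.

Step 9
Reactants: 10 1-bromo-2,5-dimethoxy-3-methylbenzene; 11 prenyl bromide (1-bromo-3-methylbut-2-ene)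
Product: 13 2,5-dimethoxy-1-methyl-3-(3-methylbut-2-en-1-yl)benzene, via aryllithium 12 (not isolated)
Conditions: n-BuLi, THF, −78 °C; then CuBr·SMe2 (10 mol %), 11, −78 → 0 °C
Reagents that add atoms: none
Why: Bromine–lithium exchange, then copper-assisted allylic substitution at the primary carbon of prenyl bromide (SN2) should give the linear prenyl arene.

Step 10
Reactants: 13 2,5-dimethoxy-1-methyl-3-(3-methylbut-2-en-1-yl)benzene
Product: 14 (2E)-4-(2,5-dimethoxy-3-methylphenyl)-2-methylbut-2-en-1-ol
Conditions: SeO2 (0.5 equiv), t-BuOOH (2 equiv), CH2Cl2, 25 °C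
Reagents that add atoms: selenium dioxide, O=[Se]=O; tert-butyl hydroperoxide, CC(C)(C)OO
Why: Riley allylic oxidation (ene reaction, then [2,3]-sigmatropic shift) attacks the methyl group trans to the chain on the more substituted alkene carbon, which fixes the E geometry of the trisubstituted alkene; the benzylic CH2 on the less substituted alkene carbon is not the preferred site.

Step 11
Reactants: 14 (2E)-4-(2,5-dimethoxy-3-methylphenyl)-2-methylbut-2-en-1-ol
Product: 15 1-[(2E)-4-chloro-3-methylbut-2-en-1-yl]-2,5-dimethoxy-3-methylbenzene
Conditions: NCS, Me2S, CH2Cl2, −20 → 0 °C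
Reagents that add atoms: N-chlorosuccinimide, O=C1CCC(=O)N1Cl
Why: Corey–Kim chlorination: chloride displaces the alkoxysulfonium group at the primary carbon without allylic transposition or loss of alkene geometry.

Step 12
Reactants: 15 1-[(2E)-4-chloro-3-methylbut-2-en-1-yl]-2,5-dimethoxy-3-methylbenzene; 7 methyl (1R,2R)-1,2-dimethyl-2-(2-oxoethyl)cyclopentane-1-carboxylate
Product: 18 (4aR,7aR)-3-[(2E)-4-(2,5-dimethoxy-3-methylphenyl)-2-methylbut-2-en-1-yl]-4a,7a-dimethyl-4,4a,5,6,7,7a-hexahydrocyclopenta[c]pyran-1(3H)-one (both C3 epimers), via allylbarium chloride 16 (not isolated), via hydroxy ester 17 (not isolated)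
Conditions: Li, biphenyl, BaI2, THF, 25 °C; 15, −78 °C; 7, −78 °C; aq. NH4Cl; then KOt-Bu (10 mol %), THF, 0 → 25 °C
Reagents that add atoms: none
Why: α-Selective allylbarium addition: the reagent formed from the chloride and activated Ba at −78 °C adds to the aldehyde through its unsubstituted carbon with retention of the E alkene, and the carbinol centre is formed unselectively because it is oxidised later; catalytic alkoxide then closes the δ-lactone by transesterification onto the cis ester, helped by the two quaternary carbons.

Step 13
Reactants: 18 (4aR,7aR)-3-[(2E)-4-(2,5-dimethoxy-3-methylphenyl)-2-methylbut-2-en-1-yl]-4a,7a-dimethyl-4,4a,5,6,7,7a-hexahydrocyclopenta[c]pyran-1(3H)-one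
Product: 19 (4aR,7aR)-3-[(2E)-4-(2,5-dimethoxy-3-methylphenyl)-2-methylbut-2-en-1-yl]-4a,7a-dimethyloctahydrocyclopenta[c]pyran-1-ol (mixture at C1 and C3)
Conditions: i-Bu2AlH, CH2Cl2, −78 °C; aq. KNaC4H4O6 (tartrate)
Reagents that add atoms: none
Why: Partial reduction of a δ-lactone to the lactol; the tetrahedral aluminium adduct is stable at −78 °C, so reduction stops at the aldehyde level.

Step 14
Reactants: 19 (4aR,7aR)-3-[(2E)-4-(2,5-dimethoxy-3-methylphenyl)-2-methylbut-2-en-1-yl]-4a,7a-dimethyloctahydrocyclopenta[c]pyran-1-ol; 20 prenyl chloride (1-chloro-3-methylbut-2-ene)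
Product: 22 1-{(1R,2R)-2-[(4E)-6-(2,5-dimethoxy-3-methylphenyl)-2-hydroxy-4-methylhex-4-en-1-yl]-1,2-dimethylcyclopentyl}-4-methylpent-3-en-1-ol (mixture at both carbinols), via prenylbarium chloride 21 (not isolated)
Conditions: Li, biphenyl, BaI2, THF, 25 °C; 20 (3 equiv), −78 °C; 19, −78 → −40 °C; aq. NH4Cl
Reagents that add atoms: none
Why: The lactol reacts as its open hydroxy aldehyde: one equivalent of the reagent deprotonates it and a further equivalent adds through the unsubstituted α-carbon (α-selective allylbarium addition), a preference the hindered neopentyl aldehyde should reinforce; the new carbinol is formed unselectively and is oxidised next.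

Step 15
Reactants: 22 1-{(1R,2R)-2-[(4E)-6-(2,5-dimethoxy-3-methylphenyl)-2-hydroxy-4-methylhex-4-en-1-yl]-1,2-dimethylcyclopentyl}-4-methylpent-3-en-1-ol
Product: 23 1-{(1R,2R)-2-[(4E)-6-(2,5-dimethoxy-3-methylphenyl)-4-methyl-2-oxohex-4-en-1-yl]-1,2-dimethylcyclopentyl}-4-methylpent-3-en-1-one
Conditions: Dess–Martin periodinane (3 equiv), pyridine, CH2Cl2, 0 → 25 °C
Reagents that add atoms: none
Why: Dess–Martin oxidation of both secondary homoallylic alcohols under buffered, near-neutral conditions, which should leave the two β,γ-unsaturated ketones unconjugated.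

Step 16
Reactants: 23 1-{(1R,2R)-2-[(4E)-6-(2,5-dimethoxy-3-methylphenyl)-4-methyl-2-oxohex-4-en-1-yl]-1,2-dimethylcyclopentyl}-4-methylpent-3-en-1-one
Product: 24 2-{(2E)-6-[(1R,2R)-1,2-dimethyl-2-(4-methylpent-3-enoyl)cyclopentyl]-3-methyl-5-oxohex-2-en-1-yl}-6-methylcyclohexa-2,5-diene-1,4-dione
Conditions: (NH4)2Ce(NO3)6 (2.5 equiv), MeCN/H2O, 0 °C
Reagents that add atoms: water, O
Why: Oxidative demethylation of the 1,4-dimethoxyarene (two one-electron oxidations with capture of water) gives the para-quinone; the arene is oxidised within minutes at 0 °C, so the alkenes and the β,γ-unsaturated ketones should survive.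

## Compound list

1 | (1R,3S)-(+)-camphoric acid, (1R,3S)-1,2,2-trimethylcyclopentane-1,3-dicarboxylic acid | OC(=O)[C@]1(C)CC[C@H](C(=O)O)C1(C)C | starting material
2 | dimethyl (1R,3S)-1,2,2-trimethylcyclopentane-1,3-dicarboxylate | COC(=O)[C@]1(C)CC[C@H](C(=O)OC)C1(C)C | intermediate
3 | (1S,3R)-3-(methoxycarbonyl)-2,2,3-trimethylcyclopentane-1-carboxylic acid | COC(=O)[C@]1(C)CC[C@H](C(=O)O)C1(C)C | intermediate
4 | methyl (4aS,5R,7aS)-4a,5-dimethyl-1,3-dioxooctahydrocyclopenta[c]pyran-5-carboxylate | COC(=O)[C@]1(C)CC[C@@H]2C(=O)OC(=O)C[C@]12C | intermediate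
5 | (1S,2S,3R)-2-{2-[methoxy(methyl)amino]-2-oxoethyl}-3-(methoxycarbonyl)-2,3-dimethylcyclopentane-1-carboxylic acid | COC(=O)[C@]1(C)CC[C@H](C(=O)O)[C@]1(C)CC(=O)N(C)OC | intermediate
6 | methyl (1R,2R)-2-{2-[methoxy(methyl)amino]-2-oxoethyl}-1,2-dimethylcyclopentane-1-carboxylate | COC(=O)[C@]1(C)CCC[C@]1(C)CC(=O)N(C)OC | intermediate
7 | methyl (1R,2R)-1,2-dimethyl-2-(2-oxoethyl)cyclopentane-1-carboxylate | COC(=O)[C@]1(C)CCC[C@]1(C)CC=O | intermediate
8 | 4-methoxy-2-methylphenol | COc1ccc(O)c(C)c1 | starting material
9 | 2-bromo-4-methoxy-6-methylphenol | COc1cc(C)c(O)c(Br)c1 | intermediate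
10 | 1-bromo-2,5-dimethoxy-3-methylbenzene | COc1cc(C)c(OC)c(Br)c1 | intermediate
11 | prenyl bromide, 1-bromo-3-methylbut-2-ene | CC(C)=CCBr | starting material
12 | (2,5-dimethoxy-3-methylphenyl)lithium | [Li]c1cc(OC)cc(C)c1OC | intermediate
13 | 2,5-dimethoxy-1-methyl-3-(3-methylbut-2-en-1-yl)benzene | COc1cc(C)c(OC)c(CC=C(C)C)c1 | intermediate
14 | (2E)-4-(2,5-dimethoxy-3-methylphenyl)-2-methylbut-2-en-1-ol | OC/C(C)=C/Cc1cc(OC)cc(C)c1OC | intermediate
15 | 1-[(2E)-4-chloro-3-methylbut-2-en-1-yl]-2,5-dimethoxy-3-methylbenzene | ClC/C(C)=C/Cc1cc(OC)cc(C)c1OC | intermediate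
16 | [(2E)-4-(2,5-dimethoxy-3-methylphenyl)-2-methylbut-2-en-1-yl]barium chloride | Cl[Ba]C/C(C)=C/Cc1cc(OC)cc(C)c1OC | intermediate
17 | methyl (1R,2R)-2-[(4E)-6-(2,5-dimethoxy-3-methylphenyl)-2-hydroxy-4-methylhex-4-en-1-yl]-1,2-dimethylcyclopentane-1-carboxylate (both carbinol epimers; drawn as the free alcohol) | COC(=O)[C@]1(C)CCC[C@]1(C)CC(O)C/C(C)=C/Cc1cc(OC)cc(C)c1OC | intermediate
18 | (4aR,7aR)-3-[(2E)-4-(2,5-dimethoxy-3-methylphenyl)-2-methylbut-2-en-1-yl]-4a,7a-dimethyl-4,4a,5,6,7,7a-hexahydrocyclopenta[c]pyran-1(3H)-one (both C3 epimers) | O=C1OC(C/C(C)=C/Cc2cc(OC)cc(C)c2OC)C[C@@]2(C)CCC[C@@]12C | intermediate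
19 | (4aR,7aR)-3-[(2E)-4-(2,5-dimethoxy-3-methylphenyl)-2-methylbut-2-en-1-yl]-4a,7a-dimethyloctahydrocyclopenta[c]pyran-1-ol (mixture at C1 and C3) | OC1OC(C/C(C)=C/Cc2cc(OC)cc(C)c2OC)C[C@@]2(C)CCC[C@@]12C | intermediate
20 | prenyl chloride, 1-chloro-3-methylbut-2-ene | CC(C)=CCCl | starting material
21 | (3-methylbut-2-en-1-yl)barium chloride | Cl[Ba]CC=C(C)C | intermediate
22 | 1-{(1R,2R)-2-[(4E)-6-(2,5-dimethoxy-3-methylphenyl)-2-hydroxy-4-methylhex-4-en-1-yl]-1,2-dimethylcyclopentyl}-4-methylpent-3-en-1-ol (mixture at both carbinols) | CC(C)=CCC(O)[C@]1(C)CCC[C@]1(C)CC(O)C/C(C)=C/Cc1cc(OC)cc(C)c1OC | intermediate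
23 | 1-{(1R,2R)-2-[(4E)-6-(2,5-dimethoxy-3-methylphenyl)-4-methyl-2-oxohex-4-en-1-yl]-1,2-dimethylcyclopentyl}-4-methylpent-3-en-1-one | CC(C)=CCC(=O)[C@]1(C)CCC[C@]1(C)CC(=O)C/C(C)=C/Cc1cc(OC)cc(C)c1OC | intermediate
24 | 2-{(2E)-6-[(1R,2R)-1,2-dimethyl-2-(4-methylpent-3-enoyl)cyclopentyl]-3-methyl-5-oxohex-2-en-1-yl}-6-methylcyclohexa-2,5-diene-1,4-dione (CNP0111393.1) | CC(C)=CCC(=O)[C@]1(C)CCC[C@]1(C)CC(=O)C/C(C)=C/CC1=CC(=O)C=C(C)C1=O | target

## Step count and risks

Total step count: 16. Longest linear sequence: 11 steps (steps 1 to 6 and 12 to 16, from 1); the side-chain branch (steps 7 to 11) joins at step 12.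

Least certain steps:

Step 3 (key step).
- Risk: palladation may go to the ring methylene β to the carboxylate through the smaller five-membered palladacycle. CO may reduce the catalyst to palladium black before C–H cleavage. Turnover may be slow because a secondary acid with an α-hydrogen binds and orients less well than the acyclic acids on which this chemistry is established.
- Fallback (known chemistry; sets out from 3, returns at 4): acid 3 is converted through its acid chloride into the N-aryl amide methyl (1R,3S)-1,2,2-trimethyl-3-{[2,3,5,6-tetrafluoro-4-(trifluoromethyl)phenyl]carbamoyl}cyclopentane-1-carboxylate F1. This is subjected to the established amide-directed γ-methyl C–H carbonylation (Pd(OAc)2, a quinoline ligand, CO, AgOAc, TEMPO), which should give the cis-fused N-aryl glutarimide F2. Heating F2 with BF3·OEt2 in MeOH opens the imide and cleaves the anilide to give the triester F3. LiOH saponifies the two unhindered esters to the diacid F4, with the tertiary ester surviving as in step 2, and Ac2O closes F4 to anhydride 4.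

Step 4.
- Risk: poor regioselectivity, with the amine attacking the ring-bound carbonyl as well, because both carbonyls lie next to the same quaternary carbon and differ only in α-branching.
- Fallback (sets out from 4, returns at 7, replacing steps 4 to 6): the anhydride is opened with MeOH and DMAP. The wanted half ester (1S,2S,3R)-2-(2-methoxy-2-oxoethyl)-3-(methoxycarbonyl)-2,3-dimethylcyclopentane-1-carboxylic acid F5 and its regioisomer 2-[(1S,2R,5S)-2,5-bis(methoxycarbonyl)-1,2-dimethylcyclopentyl]acetic acid F7 are not separated but decarboxylated together under the conditions of step 5. F5 gives the diester methyl (1R,2R)-2-(2-methoxy-2-oxoethyl)-1,2-dimethylcyclopentane-1-carboxylate F6, whereas F7 loses its arm carbon and returns diester 2, which is separated and fed back into step 2. One equivalent of i-Bu2AlH at −78 °C then reduces the unhindered ester of F6 to aldehyde 7.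

Step 12.
- Risk: attack through the substituted γ-carbon of the allylbarium, loss of alkene geometry if the reagent warms, or Wurtz coupling while the reagent is formed.
- Fallback (sets out from 15 and 6, returns at 18 through 17, replacing step 6 and the first half of step 12): chloride 15 and PhSO2Na give the allyl sulfone {[(2E)-4-(2,5-dimethoxy-3-methylphenyl)-2-methylbut-2-en-1-yl]sulfonyl}benzene F8. Its lithio derivative (n-BuLi, THF, −78 °C) is acylated at the sulfonyl-bearing carbon by Weinreb amide 6 to give the β-keto sulfone F9. SmI2 in THF/MeOH removes the sulfonyl group to give the keto ester methyl (1R,2R)-2-[(4E)-6-(2,5-dimethoxy-3-methylphenyl)-4-methyl-2-oxohex-4-en-1-yl]-1,2-dimethylcyclopentane-1-carboxylate F10. NaBH4 reduces the ketone to hydroxy ester 17, which is lactonised to 18 as in step 12.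

Step 14.
- Risk: the lactol may fail to open at −78 °C, and warming to force the opening may erode α-selectivity, so that the 1,1-dimethylallyl isomer forms.
- Fallback (sets out from 18, returns at 23, replacing steps 13 to 15): lactone 18 is treated with lithiated 3-methylbut-2-enyl phenyl sulfone (2.2 equiv, THF, −78 → 0 °C), which is acylated at its sulfonyl-bearing carbon and opens the lactone to the hydroxy keto sulfone 1-{(1R,2R)-2-[(4E)-6-(2,5-dimethoxy-3-methylphenyl)-2-hydroxy-4-methylhex-4-en-1-yl]-1,2-dimethylcyclopentyl}-4-methyl-2-(phenylsulfonyl)pent-3-en-1-one F11. SmI2 gives the hydroxy ketone 1-{(1R,2R)-2-[(4E)-6-(2,5-dimethoxy-3-methylphenyl)-2-hydroxy-4-methylhex-4-en-1-yl]-1,2-dimethylcyclopentyl}-4-methylpent-3-en-1-one F12, and Dess–Martin oxidation under the conditions of step 15 gives diketone 23.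

Step 16.
- Risk: migration of the β,γ-double bonds into conjugation in the acidic medium, or oxidative attack on the trisubstituted alkenes before the arene is consumed.
- Fallback (sets out from 22, returns at 24, exchanging the order of steps 15 and 16): diol 22 is oxidised first with (NH4)2Ce(NO3)6 to the quinone diol 2-{(2E)-5-hydroxy-6-[(1R,2R)-2-(1-hydroxy-4-methylpent-3-en-1-yl)-1,2-dimethylcyclopentyl]-3-methylhex-2-en-1-yl}-6-methylcyclohexa-2,5-diene-1,4-dione F13, so that no enone is exposed to the oxidant. Buffered Dess–Martin oxidation of F13 then gives 24.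

## Further compounds

F1 | step 3 | methyl (1R,3S)-1,2,2-trimethyl-3-{[2,3,5,6-tetrafluoro-4-(trifluoromethyl)phenyl]carbamoyl}cyclopentane-1-carboxylate | COC(=O)[C@]1(C)CC[C@H](C(=O)Nc2c(F)c(F)c(C(F)(F)F)c(F)c2F)C1(C)C
F2 | step 3 | methyl (4aS,5R,7aS)-4a,5-dimethyl-1,3-dioxo-2-[2,3,5,6-tetrafluoro-4-(trifluoromethyl)phenyl]octahydro-1H-cyclopenta[c]pyridine-5-carboxylate | COC(=O)[C@]1(C)CC[C@@H]2C(=O)N(c3c(F)c(F)c(C(F)(F)F)c(F)c3F)C(=O)C[C@]12C
F3 | step 3 | dimethyl (1R,2S,3S)-2-(2-methoxy-2-oxoethyl)-1,2-dimethylcyclopentane-1,3-dicarboxylate | COC(=O)[C@]1(C)CC[C@H](C(=O)OC)[C@]1(C)CC(=O)OC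
F4 | step 3 | (1S,2S,3R)-2-(carboxymethyl)-3-(methoxycarbonyl)-2,3-dimethylcyclopentane-1-carboxylic acid | COC(=O)[C@]1(C)CC[C@H](C(=O)O)[C@]1(C)CC(=O)O
F5 | step 4 | (1S,2S,3R)-2-(2-methoxy-2-oxoethyl)-3-(methoxycarbonyl)-2,3-dimethylcyclopentane-1-carboxylic acid | COC(=O)[C@]1(C)CC[C@H](C(=O)O)[C@]1(C)CC(=O)OC
F6 | step 4 | methyl (1R,2R)-2-(2-methoxy-2-oxoethyl)-1,2-dimethylcyclopentane-1-carboxylate | COC(=O)[C@]1(C)CCC[C@]1(C)CC(=O)OC
F7 | step 4 | 2-[(1S,2R,5S)-2,5-bis(methoxycarbonyl)-1,2-dimethylcyclopentyl]acetic acid | COC(=O)[C@]1(C)CC[C@H](C(=O)OC)[C@]1(C)CC(=O)O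
F8 | step 12 | {[(2E)-4-(2,5-dimethoxy-3-methylphenyl)-2-methylbut-2-en-1-yl]sulfonyl}benzene | O=S(=O)(C/C(C)=C/Cc1cc(OC)cc(C)c1OC)c1ccccc1
F9 | step 12 | methyl (1R,2R)-2-[(4E)-6-(2,5-dimethoxy-3-methylphenyl)-4-methyl-2-oxo-3-(phenylsulfonyl)hex-4-en-1-yl]-1,2-dimethylcyclopentane-1-carboxylate (both epimers at the sulfonyl carbon) | COC(=O)[C@]1(C)CCC[C@]1(C)CC(=O)C(/C(C)=C/Cc1cc(OC)cc(C)c1OC)S(=O)(=O)c1ccccc1
F10 | step 12 | methyl (1R,2R)-2-[(4E)-6-(2,5-dimethoxy-3-methylphenyl)-4-methyl-2-oxohex-4-en-1-yl]-1,2-dimethylcyclopentane-1-carboxylate | COC(=O)[C@]1(C)CCC[C@]1(C)CC(=O)C/C(C)=C/Cc1cc(OC)cc(C)c1OC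
F11 | step 14 | 1-{(1R,2R)-2-[(4E)-6-(2,5-dimethoxy-3-methylphenyl)-2-hydroxy-4-methylhex-4-en-1-yl]-1,2-dimethylcyclopentyl}-4-methyl-2-(phenylsulfonyl)pent-3-en-1-one (mixture of epimers) | CC(C)=CC(C(=O)[C@]1(C)CCC[C@]1(C)CC(O)C/C(C)=C/Cc1cc(OC)cc(C)c1OC)S(=O)(=O)c1ccccc1
F12 | step 14 | 1-{(1R,2R)-2-[(4E)-6-(2,5-dimethoxy-3-methylphenyl)-2-hydroxy-4-methylhex-4-en-1-yl]-1,2-dimethylcyclopentyl}-4-methylpent-3-en-1-one (both carbinol epimers) | CC(C)=CCC(=O)[C@]1(C)CCC[C@]1(C)CC(O)C/C(C)=C/Cc1cc(OC)cc(C)c1OC
F13 | step 16 | 2-{(2E)-5-hydroxy-6-[(1R,2R)-2-(1-hydroxy-4-methylpent-3-en-1-yl)-1,2-dimethylcyclopentyl]-3-methylhex-2-en-1-yl}-6-methylcyclohexa-2,5-diene-1,4-dione (mixture at both carbinols) | CC(C)=CCC(O)[C@]1(C)CCC[C@]1(C)CC(O)C/C(C)=C/CC1=CC(=O)C=C(C)C1=O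
A1 | alternative 1 | cyclopent-1-ene-1,2-dicarboxylic anhydride | O=C1OC(=O)C2=C1CCC2
A2 | alternative 1 | chloromethyl (trimethylsilyl)methyl sulfide | C[Si](C)(C)CSCCl
A3 | alternative 1 | meso thia-propellane anhydride (thiolane, cyclopentane and anhydride rings sharing the C1–C2 bond) | O=C1OC(=O)[C@]23CCC[C@]12CSC3
A4 | alternative 1 | meso cis-1,2-dimethylcyclopentane-1,2-dicarboxylic anhydride | C[C@]12CCC[C@@]1(C)C(=O)OC2=O
A5 | alternative 2 | 2-tert-butyl-6-methyl-4H-1,3-dioxin-4-one (one enantiomer; configuration of the acetal centre not encoded in the SMILES of A5 or A7) | CC1=CC(=O)OC(O1)C(C)(C)C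
A6 | alternative 2 | 1,2-dimethylcyclopentene | CC1=C(C)CCC1
A7 | alternative 2 | cis-anti-cis photoadduct (cyclobutane fused to the cyclopentane and to the dioxanone) | CC(C)(C)C1O[C@@]2(C)[C@]3(C)CCC[C@]3(C)[C@H]2C(=O)O1
A8 | alternative 2 | 2-[(1R,2R)-2-acetyl-1,2-dimethylcyclopentyl]acetic acid | CC(=O)[C@]1(C)CCC[C@]1(C)CC(=O)O
A9 | alternative 3 | butane-2,3-dione | CC(=O)C(C)=O
A10 | alternative 3 | dimethyl 3-oxopentanedioate | COC(=O)CC(=O)CC(=O)OC
A11 | alternative 3 | cis-1,5-dimethylbicyclo[3.3.0]octane-3,7-dione | O=C1C[C@]2(C)CC(=O)C[C@]2(C)C1
A12 | alternative 3 | cis-1,5-dimethylbicyclo[3.3.0]octan-3-one | O=C1C[C@]2(C)CCC[C@]2(C)C1
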